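All runs stem from a simulated flask with made-up constants, noise included.

In a closed, stirred vessel at constant volume and fixed temperature, the starting material splits between target and side product, and in Monday's run the isomer shows up late. You want to know which species leads at 20 min in blue and in green, and how much of it stands there.

| flask | starting material | temperature | remark | time |
|---|---|---|---|---|
| Saturday's | 0.25 M | 35 °C | run made earlier |  |
| Monday's | 1 M | 55 °C | run made earlier |  |
| blue | 0.50 M | 50 °C |  | 20 min |
| green | 0.50 M | 60 °C |  | 20 min |

| run | time / min | isomer of the product / % | target / % | starting material / % | side product / % |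
|---|---|---|---|---|---|
| Saturday's | 3.00 | 0.9 | 7.3 | 87.9 | 2.3 |
| Saturday's | 6.00 | 1.2 | 17.3 | 76.0 | 6.0 |
| Saturday's | 10.0 | 1.8 | 27.3 | 63.9 | 9.4 |
| Saturday's | 12.0 | 3.8 | 32.0 | 60.4 | 8.6 |
| Saturday's | 15.0 | 0.9 | 35.0 | 51.6 | 12.1 |
| Saturday's | 20.0 | 0.3 | 42.8 | 40.8 | 13.9 |
| Saturday's | 25.0 | 0 | 48.5 | 34.9 | 19.8 |
| Monday's | 1.00 | 0.1 | 18.6 | 72.0 | 8.9 |
| Monday's | 1.33 | 0 | 23.9 | 65.1 | 10.7 |
| Monday's | 2.00 | 0.9 | 31.2 | 49.4 | 17.3 |
| Monday's | 3.00 | 0 | 42.5 | 37.1 | 20.9 |
| Monday's | 5.00 | 2.1 | 52.7 | 18.8 | 27.5 |
| Monday's | 8.00 | 4.2 | 60.0 | 8.6 | 31.1 |
| Monday's | 12.0 | 6.4 | 60.9 | 2.3 | 31.3 |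

(standard deviation of a reading: 1 percentage point)

1. which of these there is most of at the end, counted by the starting material in it, blue (side product / starting material / isomer of the product / target)
2. which of these there is most of at the end, counted by the starting material in it, green (side product / starting material / isomer of the product / target)
3. how much there is at the end of the one of these that leads, in percent of the starting material charged: blue
4. how much there is at the end of the one of these that leads, in percent of the starting material charged: green

- what was read earlier has a scatter of 1 percentage point, one standard deviation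

Take the time scales from fastest to slowest. Consumption comes first: the first-order constant of the starting material reads 0.0421 min⁻¹ on Saturday and 0.307 min⁻¹ on Monday. Assuming no concentration effect, that is a factor of 7.28 across the temperature gap. Stepping ln k evenly from Monday's temperature gives 0.187 min⁻¹ for blue and 0.504 min⁻¹ for green. The half-lives are 3.71 min and 1.38 min, both shorter than the run, so nearly all is consumed even in blue.

The branching comes with it. The selectivity, meaning target plus isomer over everything formed, reads 71.0% on Saturday and 68.3% on Monday. Stepped the same way, again assuming no concentration effect, it is 68.9% for blue and 67.6% for green.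

Last on the ladder comes the leak constant, the fraction of target turning into isomer per minute. Monday's isomer gain from 5.00 min to 12.0 min, divided by that time and the target reading between, gives 0.0102 min⁻¹. Assuming it scales like consumption, it is 0.00623 min⁻¹ in blue and 0.0168 min⁻¹ in green. Those half-lives, 111 min and 41.2 min, are longer than the run.

Now iterate. Target exists for about the run minus one over the consumption constant, 14.6 min in blue and 18.0 min in green, so the first round leaks 6.29% and 20.5%. Putting that back, the leak lowers its own feed by a mean fraction of 4.55% and 15.1%, so the isomer becomes 6.00% and 17.4%. My target is 61.3% in blue and 50.2% in green, ahead of the side product in both.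

The forecast also has target leading, at 62% (57% to 66%) in blue and 52% (44% to 60%) in green, above my figures, and says of the isomer “it likely comes from target”.

The flasks give target at 62.0% in blue and target at 52.4% in green.

    starting material → target (k = 0.140 min⁻¹, Ea = 82.0 kJ mol⁻¹)
    starting material → side product (k = 0.0630 min⁻¹, Ea = 93.0 kJ mol⁻¹)
    target ⇌ isomer of the product (K = 1.40, k = 0.00600 min⁻¹, Ea = 99.0 kJ mol⁻¹, ΔH = −90.0 kJ mol⁻¹)
    (constants at 50 °C)

Against the reckoned isomer, blue holds 5.77% for 6.00%, and green holds less, 13.9% for 17.4%. Now repeat green at 45 °C. The constants become 0.114 min⁻¹ and 0.00379 min⁻¹, the selectivity 69.6%, and the time 11.2 min. Two rounds give isomer 2.90% and target 59.6%. That flask ends with isomer 2.87%, starting material 8.5% and target 61.5%.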